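The whole C15 cage is traced back to an open farnesyl chain: bonds C5–C6, C5–C11 and C4–C10 (longipinane numbering) are cut together. In the forward sense one cyclase-bound cation cascade folds achiral (2E,6E)-farnesyl diphosphate into α-longipinene. It closes the cyclobutane C4–C5–C11–C10, the six-membered ring C1–C2–C3–C4–C10–C11 and the seven-membered ring C5–C6–C7–C8–C9–C10–C11, and fixes C4, C5, C10 and C11. The step exploits the fact that these four stereocentres and all fifteen skeletal carbons of the target are those of this hydrocarbon. Oxygen follows late: allylic oxidation at C1, then enzymatic hydroxylation and acylation at C7 (tiglate) and C9 (angelate).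

Key step: step 3

Remark: longipinane numbering is used (C12 is the methyl on C3); β means the face of the seven-membered ring turned toward C4 and α the face turned toward C11; the cations and the tertiary allylic diphosphate that never leave the cyclase are treated as mechanism and get no compound number; the two hydroxylase variants are assumed to be found by screening an active-site library; C7 and C9 are left unoxidised in the cyclase substrate because C7 carries positive charge during the cascade.

Step 1
Reactants: 1 (2E,6E)-farnesol
Product: 3 (2E,6E)-farnesyl chloride, via farnesyloxydimethylsulfonium chloride 2 (not isolated)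
Conditions: NCS, Me2S, CH2Cl2, −40 to 0 °C
Reagents that add atoms: N-chlorosuccinimide, O=C1CCC(=O)N1Cl
Why: Corey–Kim chlorination, in which the alcohol is activated as alkoxysulfonium salt 2 and chloride displaces dimethyl sulfoxide at the primary allylic carbon (SN2) under cold, neutral conditions, so neither allylic transposition nor E/Z isomerisation of the 2,3-alkene is expected.

Step 2
Reactants: 3 (2E,6E)-farnesyl chloride
Product: 4 (2E,6E)-farnesyl diphosphate (isolated as the trisammonium salt)
Conditions: (n-Bu4N)3HP2O7, MeCN, rt; then Dowex 50WX8 (NH4+ form), aq NH4HCO3/i-PrOH; cellulose chromatography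
Reagents that add atoms: tris(tetrabutylammonium) hydrogen diphosphate, CCCC[N+](CCCC)(CCCC)CCCC.CCCC[N+](CCCC)(CCCC)CCCC.CCCC[N+](CCCC)(CCCC)CCCC.OP(=O)([O-])OP(=O)([O-])[O-]
Why: SN2 displacement of the primary allylic chloride by the diphosphate anion in a dipolar aprotic solvent is the standard diphosphorylation of prenyl halides and leaves both alkene geometries untouched; ion exchange gives the water-soluble salt the enzyme needs.

Step 3
Reactants: 4 (2E,6E)-farnesyl diphosphate
Product: 5 α-longipinene, (1R,2S,7R,8R) enantiomer
Conditions: recombinant α-longipinene synthase (conifer longifolene/α-longipinene synthase type, His-tagged, from E. coli), MgCl2, dithiothreitol, HEPES buffer pH 7.2, 10% glycerol, pentane overlay, 30 °C; then AgNO3-impregnated silica chromatography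
Reagents that add atoms: none
Why: Mg2+-assisted ionisation of 4 and return of diphosphate to C3 give the enzyme-bound tertiary allylic diphosphate, whose cisoid conformer re-ionises so that the distal C6=C7 alkene bonds to C5 and forms C5–C6 (11-endo macrocyclisation leaving a secondary cation at C7). A 1,3-hydride shift from C5 to C7 produces the C3–C4–C5 allyl cation, which the C10=C11 alkene captures at C5 to form C5–C11 (6-exo for the six-membered ring and 7-endo for the seven-membered ring, cation now tertiary at C10); the C3=C4 alkene then attacks C10 through C4 to form C4–C10 (4-exo, cyclobutane), and a base in the pocket removes a C2 proton from the resulting C3 cation to give the C2=C3 alkene. The closest known reaction type is the ionisation-initiated (class one) sesquiterpene synthase cyclisation of farnesyl diphosphate, as carried out by conifer longifolene/α-longipinene synthases. Because 4 is achiral, C4, C5, C10 and C11 are set by the chiral pocket, which fixes the helical sense in which the chain is folded (absolute configuration), while the small bicyclic closures allow only the cis-bridged cage (relative configuration). The step needs deprotonation of the cyclobutylcarbinyl cation at C2 in preference to its 1,2-alkyl shift toward longifolene and to proton loss from C12; nothing in the substrate can secure this, so it rests on the position of the active-site base in the chosen enzyme, and co-formed hydrocarbons are removed on the silver-loaded silica.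

Step 4
Reactants: 5 α-longipinene
Product: 6 (4R,5S,10R,11R)-longipin-2-en-1-one
Conditions: CrO3, 3,5-dimethylpyrazole, CH2Cl2, −20 °C
Reagents that add atoms: chromium trioxide, O=[Cr](=O)=O
Why: Allylic oxidation of a trisubstituted cycloalkene by the CrO3–3,5-dimethylpyrazole complex (the α-pinene-to-verbenone type of conversion) should take the only allylic ring methylene, C1, to the ketone, since the bridgehead C4–H and the C12 methyl react more slowly, and no stereocentre is made or touched.

Step 5
Reactants: 6 (4R,5S,10R,11R)-longipin-2-en-1-one
Product: 7 (4R,5S,7R,10R,11R)-7-hydroxylongipin-2-en-1-one (7β-alcohol)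
Conditions: P450 BM3 (CYP102A1) variant selected by screening for C7 (cell-free extract), NADP+ (cat.), D-glucose, glucose dehydrogenase, air (O2), K2HPO4/KH2PO4 buffer pH 8.0, 2% DMSO, 25 °C
Reagents that add atoms: dioxygen, O=O
Why: Cytochrome P450 monooxygenation (hydrogen abstraction by the iron-oxo species, then oxygen rebound with retention) of an unactivated ring methylene is established for engineered variants of this enzyme on terpenoid ketones and lactones; C7 is a CH2 flanked by a gem-dimethyl carbon and remote from the electron-poor enone, the kind of site such variants prefer, and the fit of 6 in the selected pocket should deliver oxygen to the pseudo-equatorial hydrogen on the β face, which sets C7 as R.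

Step 6
Reactants: 7 (4R,5S,7R,10R,11R)-7-hydroxylongipin-2-en-1-one; 8 tiglic acid
Product: 10 (4R,5S,7R,10R,11R)-7-tigloyloxylongipin-2-en-1-one, via tiglic 2,4,6-trichlorobenzoic anhydride 9 (not isolated)
Conditions: 8, 2,4,6-trichlorobenzoyl chloride, Et3N, toluene, rt; then 7, DMAP, toluene, 60 °C
Reagents that add atoms: none
Why: Yamaguchi esterification, in which the hindered alcohol attacks the unshielded tigloyl carbonyl of mixed anhydride 9 under DMAP catalysis; the E acid is the stable isomer, so nucleophilic catalysis is harmless, and C7 keeps its configuration because its C–O bond is not broken.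

Step 7
Reactants: 10 (4R,5S,7R,10R,11R)-7-tigloyloxylongipin-2-en-1-one
Product: 11 (4R,5S,7R,9R,10R,11R)-9-hydroxy-7-tigloyloxylongipin-2-en-1-one (9α-alcohol)
Conditions: second P450 BM3 (CYP102A1) variant selected by screening for C9 of 10 (purified enzyme, esterase-free), NADP+ (cat.), D-glucose, glucose dehydrogenase, air (O2), K2HPO4/KH2PO4 buffer pH 8.0, 5% DMSO, 25 °C
Reagents that add atoms: dioxygen, O=O
Why: The same P450 C–H hydroxylation, now at the ring methylene next to the quaternary C10, with C7 blocked by the ester; oxygen rebound should outrun opening of the cyclobutylcarbinyl radical, and the selected pocket should abstract the pseudo-axial hydrogen on the α face and return oxygen with retention, which sets C9 as R, trans to the C7 ester.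

Step 8
Reactants: 11 (4R,5S,7R,9R,10R,11R)-9-hydroxy-7-tigloyloxylongipin-2-en-1-one; 12 angelic acid
Product: 14 (4R,5S,7R,9R,10R,11R)-9-angeloyloxy-7-tigloyloxylongipin-2-en-1-one (target), via angelic 2,4,6-trichlorobenzoic anhydride 13 (not isolated)
Conditions: 12, 2,4,6-trichlorobenzoyl chloride, Et3N, toluene, rt; then 11, toluene, 80 °C (no DMAP)
Reagents that add atoms: none
Why: Yamaguchi-type angeloylation through mixed anhydride 13 without nucleophilic catalyst or strong base, so that the Z acid is transferred without conjugate addition–elimination and hence without Z to E isomerisation; C9 keeps its configuration because its C–O bond is not broken.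

Compound list
1 | (2E,6E)-farnesol | CC(C)=CCC/C(C)=C/CC/C(C)=C/CO | starting material
2 | (2E,6E)-farnesyloxydimethylsulfonium chloride | CC(C)=CCC/C(C)=C/CC/C(C)=C/CO[S+](C)C.[Cl-] | intermediate (not isolated)
3 | (2E,6E)-farnesyl chloride | CC(C)=CCC/C(C)=C/CC/C(C)=C/CCl | intermediate
4 | (2E,6E)-farnesyl diphosphate (handled as trisammonium salt, drawn as the acid) | CC(C)=CCC/C(C)=C/CC/C(C)=C/COP(=O)(O)OP(=O)(O)O | intermediate
5 | α-longipinene, (1R,2S,7R,8R)-2,6,6,9-tetramethyltricyclo[5.4.0.0(2,8)]undec-9-ene, (4R,5R,10S,11R) in longipinane numbering | C1CCC(C)(C)[C@@H]2[C@H]3CC=C(C)[C@@H]2[C@]31C | intermediate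
6 | (4R,5S,10R,11R)-longipin-2-en-1-one | C1CCC(C)(C)[C@@H]2[C@H]3C(=O)C=C(C)[C@@H]2[C@]31C | intermediate
7 | (4R,5S,7R,10R,11R)-7-hydroxylongipin-2-en-1-one (7β-OH, on the ring face toward C4) | C1C[C@@H](O)C(C)(C)[C@@H]2[C@H]3C(=O)C=C(C)[C@@H]2[C@]31C | intermediate
8 | tiglic acid, (E)-2-methylbut-2-enoic acid | C/C=C(\C)C(=O)O | starting material
9 | tiglic 2,4,6-trichlorobenzoic anhydride | C/C=C(\C)C(=O)OC(=O)c1c(Cl)cc(Cl)cc1Cl | intermediate (not isolated)
10 | (4R,5S,7R,10R,11R)-7-tigloyloxylongipin-2-en-1-one | C1C[C@@H](OC(=O)/C(C)=C/C)C(C)(C)[C@@H]2[C@H]3C(=O)C=C(C)[C@@H]2[C@]31C | intermediate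
11 | (4R,5S,7R,9R,10R,11R)-9-hydroxy-7-tigloyloxylongipin-2-en-1-one (9α-OH, on the ring face toward C11) | O[C@@H]1C[C@@H](OC(=O)/C(C)=C/C)C(C)(C)[C@@H]2[C@H]3C(=O)C=C(C)[C@@H]2[C@]31C | intermediate
12 | angelic acid, (Z)-2-methylbut-2-enoic acid | C/C=C(/C)C(=O)O | starting material
13 | angelic 2,4,6-trichlorobenzoic anhydride | C/C=C(/C)C(=O)OC(=O)c1c(Cl)cc(Cl)cc1Cl | intermediate (not isolated)
14 | (4R,5S,7R,9R,10R,11R)-9-angeloyloxy-7-tigloyloxylongipin-2-en-1-one | C/C=C(/C)C(=O)O[C@@H]1C[C@@H](OC(=O)/C(C)=C/C)C(C)(C)[C@@H]2[C@H]3C(=O)C=C(C)[C@@H]2[C@]31C | target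

Total step count: 8
Longest linear sequence: 8 steps (1 to 14)

Steps most likely to fail

Step 5. Oxygen rebound may reach C7 from the wrong face, or the alcohol may be oxidised on to the ketone, because the two C7 hydrogens differ little in reactivity. The fallback sets out from 6 and accepts any hydroxylase that is only site-selective for C7. The epimeric alcohol, (4R,5S,7S,10R,11R)-7-hydroxylongipin-2-en-1-one F1, alone or mixed with 7, would be oxidised with Dess–Martin periodinane (NaHCO3, CH2Cl2) to (4R,5S,10R,11R)-longipin-2-ene-1,7-dione F2. The C7 configuration would then be set chemically instead of by the enzyme: NaBH4 in MeOH/CH2Cl2 at −78 °C should reduce the saturated C7 ketone ahead of the conjugated C1 ketone. Attack from the pseudo-axial direction should give the pseudo-equatorial 7β-alcohol, as small hydrides do with 2,2-dimethylcycloalkanones. The fallback comes back to the route at 7.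

Step 7. Hydroxylation of 10 may put oxygen on the β face of C9 or over-oxidise, since the required hydrogen is the more hindered pseudo-axial one. The fallback sets out from 10 and accepts a C9-selective but face-unselective variant. The epimer, (4R,5S,7R,9S,10R,11R)-9-hydroxy-7-tigloyloxylongipin-2-en-1-one F3, alone or mixed with 11, would be oxidised with buffered Dess–Martin periodinane to (4R,5S,7R,10R,11R)-7-tigloyloxylongipin-2-ene-1,9-dione F4. One equivalent of KBH(s-Bu)3 in THF at −78 °C should then attack the C9 carbonyl from the open pseudo-equatorial direction and give the pseudo-axial 9α-alcohol. The β,β-disubstituted enone and the α,β-disubstituted tiglate are expected to react more slowly with this bulky hydride in the cold. The fallback comes back to the route at 11.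

Step 8. Slow acylation of the hindered pseudo-axial C9 alcohol gives the activated angeloyl unit time to isomerise from Z to E, which would give the ditiglate, or the acylation may stall. The fallback sets out from 11 and builds the Z alkene on the ester instead of transferring it. Esterification with 2-[bis(2,2,2-trifluoroethoxy)phosphoryl]propanoic acid (DCC, DMAP, CH2Cl2, then warming if needed) should give (4R,5S,7R,9R,10R,11R)-9-{2-[bis(2,2,2-trifluoroethoxy)phosphoryl]propanoyloxy}-7-tigloyloxylongipin-2-en-1-one F5, as a mixture of epimers at the phosphonate-bearing carbon. This saturated acid has no geometry to lose. Deprotonation of the phosphonate with KN(SiMe3)2 and 18-crown-6 in THF at −78 °C, then acetaldehyde, should give the Z-trisubstituted ester by Still–Gennari olefination. The fallback comes back to the route at 14.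

Further compounds
F1 | step 5 | (4R,5S,7S,10R,11R)-7-hydroxylongipin-2-en-1-one | C1C[C@H](O)C(C)(C)[C@@H]2[C@H]3C(=O)C=C(C)[C@@H]2[C@]31C
F2 | step 5 | (4R,5S,10R,11R)-longipin-2-ene-1,7-dione | C1CC(=O)C(C)(C)[C@@H]2[C@H]3C(=O)C=C(C)[C@@H]2[C@]31C
F3 | step 7 | (4R,5S,7R,9S,10R,11R)-9-hydroxy-7-tigloyloxylongipin-2-en-1-one | O[C@H]1C[C@@H](OC(=O)/C(C)=C/C)C(C)(C)[C@@H]2[C@H]3C(=O)C=C(C)[C@@H]2[C@]31C
F4 | step 7 | (4R,5S,7R,10R,11R)-7-tigloyloxylongipin-2-ene-1,9-dione | O=C1C[C@@H](OC(=O)/C(C)=C/C)C(C)(C)[C@@H]2[C@H]3C(=O)C=C(C)[C@@H]2[C@]31C
F5 | step 8 | (4R,5S,7R,9R,10R,11R)-9-{2-[bis(2,2,2-trifluoroethoxy)phosphoryl]propanoyloxy}-7-tigloyloxylongipin-2-en-1-one | CC(C(=O)O[C@@H]1C[C@@H](OC(=O)/C(C)=C/C)C(C)(C)[C@@H]2[C@H]3C(=O)C=C(C)[C@@H]2[C@]31C)P(=O)(OCC(F)(F)F)OCC(F)(F)F
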